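**Plan**

- Retrosynthesis (labdane numbering): the imide arm is cut at C12–C13 and C16–N (aldol, cyclative release of the auxiliary), C17 at C8=C17 (Wittig), chlorine at C2–Cl (C–H chlorination), ring A at C3–C4 (enolate alkylation), ring B at C5–C10 (radical conjugate cyclisation), then C9–C10 (alkenyl conjugate addition) and C8–C9 (alkynylation).
- Forward: C8 carbinol by catalytic asymmetric alkynylation → butenolide → trans lactone → ring B by hydrogen-atom-transfer closure of C5–C10 → ring A by C3–C4 alkylation → C2 chlorination → lactone unravelled to C8=CH2 and the C12 aldehyde → aldol and succinimide.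
- Enabling feature: C10 is the methyl-bearing quaternary ring-fusion carbon of rings A/B, so it can be a tertiary radical born from a C10=C20 alkene. C5, the other ring-fusion carbon, is β to C4, which carries the oxidised C18, so it can be the β-carbon of a C5=C4(Me)–C18O2Me enoate.
- Helpers: a γ-lactone C8–O–C12(=O) as temporary ring (fixes the chair of the closure, later deactivates ring B for the chlorination, finally gives the C8 ketone and C12 aldehyde); C18 kept at the ester level (acceptor, then enolate, then reduced to the CH2OH of the target).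
- Stereochemistry: C8 from the catalyst (erased later) → C9 (anti addition) → C5 and C10 together in the key step → C4 (allylic-strain-controlled alkylation) → C2 (equatorial chlorine transfer); C12/C13 from (R)-4-benzyloxazolidinone (Evans syn aldol).

Key step: step 6

Remark: decalin compounds are named with labdane numbering (C1–C10 rings, C5/C10 ring fusion, C11–C12 on C9, C13–C16 imide carbons, C17 on C8, C18 = 4α carbon, C19 = 4β methyl, C20 = C10 methyl; α is the face opposite to C20).
Remark: (S,S)-ProPhenol is assumed to give the (R)-carbinol with this aliphatic aldehyde; if the facial sense is the opposite, (R,R)-ProPhenol is used and nothing else changes.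

Step 1
Reactants: 1 pent-4-enal; 2 methyl methacrylate
Product: 3 methyl (2E)-2-methyl-6-oxohex-2-enoate
Conditions: RuCl2(=CHPh)(PCy3)(H2IMes) (second-generation Grubbs catalyst, 3 mol %), 2 (5 equiv), CH2Cl2, 40 °C
Reagents that add atoms: none
Why: Olefin cross-metathesis of a terminal alkene with a 1,1-disubstituted acrylate should give the trisubstituted E-enoate (C5=C4 with the C19 methyl and the C18 ester) under thermodynamic control while ethene escapes; no stereocentre is formed.

Step 2
Reactants: 3 methyl (2E)-2-methyl-6-oxohex-2-enoate; 4 methyl propiolate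
Product: 6 dimethyl (2E,6R)-6-hydroxy-2-methylnon-2-en-7-ynedioate, via alkynylzinc reagent 5 (not isolated)
Conditions: Me2Zn (3 equiv), (S,S)-ProPhenol (20 mol %), Ph3PO (40 mol %), PhMe, 4 °C, slow addition of 3
Reagents that add atoms: none
Why: Catalytic asymmetric alkynylation (zinc acetylide addition under a dinuclear zinc–ProPhenol catalyst) of the aliphatic aldehyde, in which the chiral catalyst selects the aldehyde face and sets the C8 carbinol as R, the only core stereocentre that comes from a catalyst.

Step 3
Reactants: 6 dimethyl (2E,6R)-6-hydroxy-2-methylnon-2-en-7-ynedioate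
Product: 8 methyl (2E)-2-methyl-5-[(2R)-5-oxo-2,5-dihydrofuran-2-yl]pent-2-enoate, via Z-hydroxy diester 7 (not isolated)
Conditions: H2 (1 atm), Pd/CaCO3 poisoned with Pb(OAc)2 (Lindlar catalyst), quinoline, EtOAc, 23 °C; then PPTS (cat.), PhMe, 60 °C
Reagents that add atoms: none
Why: Lindlar semihydrogenation gives the Z-enoate, whose C8 hydroxyl then closes the butenolide by acid-catalysed lactonisation; C8 is not touched and the trisubstituted enoate is not reduced.

Step 4
Reactants: 9 5-chloropent-1-yne
Product: 10 2-bromo-5-chloropent-1-ene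
Conditions: HBr, Et4NBr, CH2Cl2, 40 °C
Reagents that add atoms: hydrogen bromide, Br
Why: Bromide-assisted Markovnikov hydrobromination of the terminal alkyne places bromine on the internal carbon (future C10) and leaves the primary chloride (future C3) intact.

Step 5
Reactants: 10 2-bromo-5-chloropent-1-ene; 8 methyl (2E)-2-methyl-5-[(2R)-5-oxo-2,5-dihydrofuran-2-yl]pent-2-enoate
Product: 12 methyl (2E)-5-[(2R,3R)-3-(5-chloropent-1-en-2-yl)-5-oxooxolan-2-yl]-2-methylpent-2-enoate, via Grignard reagent 11 (not isolated)
Conditions: Mg, THF, 45 °C; then CuBr·SMe2 (10 mol %), 8, THF, −78 → −40 °C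
Reagents that add atoms: none
Why: Copper-catalysed conjugate addition of the alkenyl Grignard reagent to the butenolide should occur anti to the C8 substituent (1,2-induction on the five-membered ring) and so set C9 trans to C8, while the α-methyl-β-alkyl enoate is too unreactive to compete.

Step 6
Reactants: 12 methyl (2E)-5-[(2R,3R)-3-(5-chloropent-1-en-2-yl)-5-oxooxolan-2-yl]-2-methylpent-2-enoate
Product: 13 methyl 2-[(3aR,4S,5S,7aR)-4-(3-chloropropyl)-4-methyl-2-oxooctahydro-1-benzofuran-5-yl]propanoate (both C4 epimers)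
Conditions: Fe(acac)3 (30 mol %), PhSiH3 (3 equiv), EtOH/(CH2OH)2 (5:1), 0.02 M, 40 °C
Reagents that add atoms: none
Why: A trivalent iron hydride formed from Fe(acac)3, PhSiH3 and EtOH transfers a hydrogen atom to C20 of the electron-rich 1,1-disubstituted alkene, the tertiary C10 radical adds to C5, the β-carbon of the α-methyl enoate, and the C4 α-ester radical is reduced by divalent iron to an enolate that ethanol protonates. The closest known reaction type is the iron-hydride hydrogen-atom-transfer reductive olefin coupling in its intramolecular form (a Giese cyclisation). Ring B is closed in the 6-exo-trig mode through a chair transition state in which the trans-fused lactone holds the C8 oxygen and C11 equatorial. C5 is set by the enoate arm taking the equatorial site (H5 axial, cis to H9), and C10 by the 3-chloropropyl arm taking the equatorial site and the new methyl the axial one, because an axial chain has no rotamer free of a syn-pentane contact with C11, with the C5 arm or with the axial ring hydrogens; C4 is formed without control and is erased in step 8. The step needs hydrogen-atom transfer to the C10=C20 alkene only and ring closure faster than reduction of the radical; the electron-poor trisubstituted enoate is a poor hydrogen-atom acceptor, and high dilution with an activated acceptor in 6-exo reach should secure the closure.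

Step 7
Reactants: 13 methyl 2-[(3aR,4S,5S,7aR)-4-(3-chloropropyl)-4-methyl-2-oxooctahydro-1-benzofuran-5-yl]propanoate
Product: 14 methyl 2-[(3aR,4S,5S,7aR)-4-(3-iodopropyl)-4-methyl-2-oxooctahydro-1-benzofuran-5-yl]propanoate (both C4 epimers)
Conditions: NaI (5 equiv), acetone, 56 °C
Reagents that add atoms: sodium iodide, [Na+].[I-]
Why: Finkelstein exchange, driven by precipitation of NaCl from acetone, turns the primary chloride at C3 into the iodide needed for ring closure; no stereocentre is touched.

Step 8
Reactants: 14 methyl 2-[(3aR,4S,5S,7aR)-4-(3-iodopropyl)-4-methyl-2-oxooctahydro-1-benzofuran-5-yl]propanoate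
Product: 17 methyl 13,14,15,16,17-pentanor-8α,12-labdanolid-18-oate (5α-H, 9α-H, 10β-Me, 4β-Me, 4α-CO2Me), via lithium carboxylate 15 (not isolated), via hydroxy acid 16 (not isolated)
Conditions: LiOH·H2O (1.05 equiv), THF/H2O, 0 °C; concentrate, azeotrope with PhMe; LiN(iPr)2 (2.2 equiv), THF/DMPU, −78 → 0 °C; then 3 M HCl, THF, 50 °C
Reagents that add atoms: none
Why: Intramolecular ester enolate alkylation (6-exo-tet), run on the ring-opened hydroxy carboxylate so that C11 cannot be enolised (a polyanion alkylation of the Fráter–Seebach type, in which an alkoxide does not compete with the enolate carbon), should close ring A through a chair in which the enolate double bond eclipses H5 to avoid allylic 1,3-strain, which places the C18 ester equatorial (α) and the C19 methyl axial (β) at C4, and the acid then relactonises.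

Step 9
Reactants: 17 methyl 13,14,15,16,17-pentanor-8α,12-labdanolid-18-oate
Product: 18 methyl 2α-chloro-13,14,15,16,17-pentanor-8α,12-labdanolid-18-oate
Conditions: N-chloro-N-tert-butyl-3,5-bis(trifluoromethyl)benzamide (1.2 equiv), Cs2CO3, PhH, visible light, 55 °C
Reagents that add atoms: N-chloro-N-tert-butyl-3,5-bis(trifluoromethyl)benzamide, CC(C)(C)N(Cl)C(=O)c1cc(cc(c1)C(F)(F)F)C(F)(F)F
Why: Site-selective radical-chain C–H chlorination by a bulky, electrophilic amidyl radical, a reaction type established on decalin lactones such as sclareolide, should take the C2 hydrogen (C1 and C3 flank quaternary carbons, C3 and ring B are deactivated by the ester and the lactone) and deliver chlorine to the α (equatorial) face because the axial C19 and C20 methyl groups block the β face.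

Step 10
Reactants: 18 methyl 2α-chloro-13,14,15,16,17-pentanor-8α,12-labdanolid-18-oate
Product: 19 methyl 2α-chloro-8α-hydroxy-12-[methoxy(methyl)amino]-12-oxo-13,14,15,16,17-pentanorlabdan-18-oate
Conditions: MeNHOMe·HCl (3 equiv), i-PrMgCl (6 equiv), THF, −20 → 0 °C
Reagents that add atoms: N,O-dimethylhydroxylamine hydrochloride, CNOC.Cl
Why: Weinreb amide formation by aminolysis of the γ-lactone with the chloromagnesium amide frees the C8 hydroxyl and fixes C12 at the acyl level, while the hindered C18 ester and the secondary chloride are not attacked.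

Step 11
Reactants: 19 methyl 2α-chloro-8α-hydroxy-12-[methoxy(methyl)amino]-12-oxo-13,14,15,16,17-pentanorlabdan-18-oate
Product: 20 methyl 2α-chloro-12-[methoxy(methyl)amino]-8,12-dioxo-13,14,15,16,17-pentanorlabdan-18-oate
Conditions: Dess–Martin periodinane, CH2Cl2, 23 °C
Reagents that add atoms: none
Why: Dess–Martin oxidation of the secondary C8 alcohol gives the ketone under near-neutral conditions and removes the C8 stereocentre once its relay work is done.

Step 12
Reactants: 20 methyl 2α-chloro-12-[methoxy(methyl)amino]-8,12-dioxo-13,14,15,16,17-pentanorlabdan-18-oate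
Product: 21 methyl 2α-chloro-12-[methoxy(methyl)amino]-12-oxo-13,14,15,16-tetranorlabd-8(17)-en-18-oate
Conditions: Ph3PCH3Br, KOtBu, THF, 0 → 50 °C
Reagents that add atoms: methyltriphenylphosphonium bromide, C[P+](c1ccccc1)(c1ccccc1)c1ccccc1.[Br-]
Why: Wittig methylenation of the C8 ketone installs C17 as the exocyclic alkene, and any enolisation towards C9 returns the side chain to its equatorial (natural) position.

Step 13
Reactants: 21 methyl 2α-chloro-12-[methoxy(methyl)amino]-12-oxo-13,14,15,16-tetranorlabd-8(17)-en-18-oate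
Product: 22 2α-chloro-18-hydroxy-13,14,15,16-tetranorlabd-8(17)-en-12-al
Conditions: LiAlH4, THF, −40 → 0 °C
Reagents that add atoms: none
Why: Hydride reduction by LiAlH4 takes the C18 ester to the primary alcohol while the Weinreb amide stops at the chelated tetrahedral adduct, which gives the C12 aldehyde only on work-up; the equatorial secondary chloride is inert.

Step 14
Reactants: 22 2α-chloro-18-hydroxy-13,14,15,16-tetranorlabd-8(17)-en-12-al
Product: 23 2α-chloro-18-(triethylsilyloxy)-13,14,15,16-tetranorlabd-8(17)-en-12-al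
Conditions: Et3SiCl, imidazole, CH2Cl2, 0 °C
Reagents that add atoms: chlorotriethylsilane, CC[Si](Cl)(CC)CC
Why: Silylation of the neopentyl C18 alcohol masks the only acidic proton before the boron aldol reaction.

Step 15
Reactants: 24 (R)-4-benzyl-1,3-oxazolidin-2-one; 25 3-cyanopropanoic acid
Product: 26 4-[(4R)-4-benzyl-2-oxo-1,3-oxazolidin-3-yl]-4-oxobutanenitrile
Conditions: DCC, DMAP (cat.), CH2Cl2, 0 → 23 °C
Reagents that add atoms: none
Why: Carbodiimide-mediated N-acylation (Steglich type, DMAP catalysis) joins the acid to the auxiliary without the strong base that the acidic α-cyano protons would not tolerate.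

Step 16
Reactants: 26 4-[(4R)-4-benzyl-2-oxo-1,3-oxazolidin-3-yl]-4-oxobutanenitrile; 23 2α-chloro-18-(triethylsilyloxy)-13,14,15,16-tetranorlabd-8(17)-en-12-al
Product: 28 (4R)-4-benzyl-3-[(12S,13R)-aldol adduct] oxazolidinone: C16 acyl oxazolidinone bearing CH2CN on C13 and OH on C12 of the 18-silyloxy decalin, via boron enolate 27 (not isolated)
Conditions: Bu2BOTf, i-Pr2NEt, CH2Cl2, −78 → 0 °C; then 23, −78 → 0 °C; pH 7 buffer, MeOH, H2O2
Reagents that add atoms: none
Why: Evans syn aldol reaction through the Z-boron enolate and a Zimmerman–Traxler chair, in which the (R)-benzyl auxiliary shields one enolate face, should set C13 as R and C12 as S.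

Step 17
Reactants: 28 Evans syn aldol adduct
Product: 31 haterumaimide J, via primary amide 29 (not isolated), via silyl ether 30 (not isolated)
Conditions: PtH(PMe2OH)(PMe2O)2H (5 mol %), EtOH/H2O, 80 °C; DBU (1.1 equiv), THF, 0 °C; 1 M HCl, THF, 23 °C
Reagents that add atoms: water, O
Why: Platinum-catalysed neutral hydration of the nitrile gives the primary amide, whose nitrogen then acylates intramolecularly (5-exo-trig) on the imide carbonyl with release of the auxiliary to form the succinimide, and dilute acid removes the silyl ether without touching a stereocentre.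

**Compound list**

1 | pent-4-enal | C=CCCC=O | starting material
2 | methyl methacrylate | C=C(C)C(=O)OC | starting material
3 | methyl (2E)-2-methyl-6-oxohex-2-enoate | O=CCC/C=C(\C)C(=O)OC | intermediate
4 | methyl propiolate | C#CC(=O)OC | starting material
5 | methyl 3-(methylzincio)prop-2-ynoate (alkynylzinc reagent) | C[Zn]C#CC(=O)OC | intermediate
6 | dimethyl (2E,6R)-6-hydroxy-2-methylnon-2-en-7-ynedioate | COC(=O)C#C[C@H](O)CC/C=C(\C)C(=O)OC | intermediate
7 | dimethyl (2E,6R,7Z)-6-hydroxy-2-methylnona-2,7-dienedioate | COC(=O)/C=C\[C@H](O)CC/C=C(\C)C(=O)OC | intermediate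
8 | methyl (2E)-2-methyl-5-[(2R)-5-oxo-2,5-dihydrofuran-2-yl]pent-2-enoate | O=C1O[C@H](CC/C=C(\C)C(=O)OC)C=C1 | intermediate
9 | 5-chloropent-1-yne | C#CCCCCl | starting material
10 | 2-bromo-5-chloropent-1-ene | C=C(Br)CCCCl | intermediate
11 | (5-chloropent-1-en-2-yl)magnesium bromide | C=C([Mg]Br)CCCCl | intermediate
12 | methyl (2E)-5-[(2R,3R)-3-(5-chloropent-1-en-2-yl)-5-oxooxolan-2-yl]-2-methylpent-2-enoate | C=C(CCCCl)[C@H]1CC(=O)O[C@@H]1CC/C=C(\C)C(=O)OC | intermediate
13 | methyl 2-[(3aR,4S,5S,7aR)-4-(3-chloropropyl)-4-methyl-2-oxooctahydro-1-benzofuran-5-yl]propanoate (both C4 epimers) | ClCCC[C@@]1(C)[C@H](C(C)C(=O)OC)CC[C@H]2OC(=O)C[C@H]12 | intermediate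
14 | methyl 2-[(3aR,4S,5S,7aR)-4-(3-iodopropyl)-4-methyl-2-oxooctahydro-1-benzofuran-5-yl]propanoate (both C4 epimers) | ICCC[C@@]1(C)[C@H](C(C)C(=O)OC)CC[C@H]2OC(=O)C[C@H]12 | intermediate
15 | lithium carboxylate of the ring-opened lactone of 14 (C8 hydroxyl free, C12 carboxylate) | ICCC[C@@]1(C)[C@H](C(C)C(=O)OC)CC[C@@H](O)[C@@H]1CC(=O)[O-].[Li+] | intermediate
16 | 8α-hydroxy-18-methoxy-18-oxo-13,14,15,16,17-pentanorlabdan-12-oic acid | OC(=O)C[C@H]1[C@H](O)CC[C@H]2[C@](C)(C(=O)OC)CCC[C@]12C | intermediate
17 | methyl 13,14,15,16,17-pentanor-8α,12-labdanolid-18-oate | O=C1O[C@@H]2CC[C@H]3[C@](C)(C(=O)OC)CCC[C@]3(C)[C@H]2C1 | intermediate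
18 | methyl 2α-chloro-13,14,15,16,17-pentanor-8α,12-labdanolid-18-oate | O=C1O[C@@H]2CC[C@H]3[C@](C)(C(=O)OC)C[C@H](Cl)C[C@]3(C)[C@H]2C1 | intermediate
19 | methyl 2α-chloro-8α-hydroxy-12-[methoxy(methyl)amino]-12-oxo-13,14,15,16,17-pentanorlabdan-18-oate | CON(C)C(=O)C[C@H]1[C@H](O)CC[C@H]2[C@](C)(C(=O)OC)C[C@H](Cl)C[C@]12C | intermediate
20 | methyl 2α-chloro-12-[methoxy(methyl)amino]-8,12-dioxo-13,14,15,16,17-pentanorlabdan-18-oate | CON(C)C(=O)C[C@H]1C(=O)CC[C@H]2[C@](C)(C(=O)OC)C[C@H](Cl)C[C@]12C | intermediate
21 | methyl 2α-chloro-12-[methoxy(methyl)amino]-12-oxo-13,14,15,16-tetranorlabd-8(17)-en-18-oate | CON(C)C(=O)C[C@H]1C(=C)CC[C@H]2[C@](C)(C(=O)OC)C[C@H](Cl)C[C@]12C | intermediate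
22 | 2α-chloro-18-hydroxy-13,14,15,16-tetranorlabd-8(17)-en-12-al | O=CC[C@H]1C(=C)CC[C@H]2[C@](C)(CO)C[C@H](Cl)C[C@]12C | intermediate
23 | 2α-chloro-18-(triethylsilyloxy)-13,14,15,16-tetranorlabd-8(17)-en-12-al | O=CC[C@H]1C(=C)CC[C@H]2[C@](C)(CO[Si](CC)(CC)CC)C[C@H](Cl)C[C@]12C | intermediate
24 | (R)-4-benzyl-1,3-oxazolidin-2-one | O=C1N[C@H](Cc2ccccc2)CO1 | starting material
25 | 3-cyanopropanoic acid | N#CCCC(=O)O | starting material
26 | 4-[(4R)-4-benzyl-2-oxo-1,3-oxazolidin-3-yl]-4-oxobutanenitrile | N#CCCC(=O)N1[C@H](Cc2ccccc2)COC1=O | intermediate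
27 | Z-dibutylboron enolate of 26 | N#CC/C=C(\OB(CCCC)CCCC)N1[C@H](Cc2ccccc2)COC1=O | intermediate
28 | (4R)-4-benzyl-3-acyl-oxazolidin-2-one, Evans syn aldol adduct (12S,13R; CH2CN on C13, OH on C12, 18-OSiEt3, 2α-Cl, 8(17)-ene) | N#CC[C@@H](C(=O)N3[C@H](Cc4ccccc4)COC3=O)[C@@H](O)C[C@H]1C(=C)CC[C@H]2[C@](C)(CO[Si](CC)(CC)CC)C[C@H](Cl)C[C@]12C | intermediate
29 | primary amide from hydration of the nitrile of 28 | NC(=O)C[C@@H](C(=O)N3[C@H](Cc4ccccc4)COC3=O)[C@@H](O)C[C@H]1C(=C)CC[C@H]2[C@](C)(CO[Si](CC)(CC)CC)C[C@H](Cl)C[C@]12C | intermediate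
30 | 18-O-triethylsilyl haterumaimide J | C=C1CC[C@H]2[C@](C)(CO[Si](CC)(CC)CC)C[C@H](Cl)C[C@]2(C)[C@H]1C[C@H](O)[C@H]1CC(=O)NC1=O | intermediate
31 | haterumaimide J (12S,13R; 2α-Cl, 18-OH) | C=C1CC[C@H]2[C@](C)(CO)C[C@H](Cl)C[C@]2(C)[C@H]1C[C@H](O)[C@H]1CC(=O)NC1=O | target

**Step count and risks**

Total steps: 17. Longest linear sequence: 15 (steps 1–3, 5–14, 16, 17).

Steps most likely to fail:

1. Step 6 (key step). The tertiary C10 radical may be reduced (net hydrogenation of the C10=C20 alkene) or the alkene isomerised before 6-exo closure, or the closure may discriminate the two faces of C10 too little at the temperature the iron hydride needs. Fallback, setting out from 12 and returning at 13: Markovnikov addition of HBr (CH2Cl2, −78 °C) should give the tertiary bromide F1. Bromine abstraction by a silyl radical ((Me3Si)3SiH by syringe pump, Et3B/air, PhMe, 0 °C) would generate the same C10 radical with no metal hydride present and at low temperature; Giese cyclisation and hydrogen transfer from the silane lead to 13.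

2. Step 9. Hydrogen abstraction at C1, C3 or C6 may compete with C2, or chlorine may be delivered to both faces. Fallback, setting out from 17 and returning at 18: electrochemical C–H oxidation with a quinuclidine mediator (Me4NBF4, HFIP/MeCN, O2, carbon anode), a reaction type that oxidises the C2 methylene of decalin lactones of this kind, should give the 2-oxo lactone F2. NaBH4 (MeOH, 0 °C) can approach only from the α face and should give the axial 2β-alcohol F3. Appel chlorination (PPh3, CCl4, 60 °C) with inversion then gives 18.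

3. Step 8. The trilithio species may be poorly soluble so that enolisation at C4 stays incomplete, or the free C8 alkoxide may alkylate on oxygen. Fallback, setting out from 14 and returning at 17: LiOH (THF/H2O) to 15 as in step 8, then TBSOTf/2,6-lutidine (CH2Cl2) should give the bis-silyl derivative F4. Aqueous K2CO3/MeOH would cleave the silyl ester to the silyloxy acid F5. LiN(iPr)2 (2.1 equiv, THF/DMPU, −78 → 0 °C) would close ring A to the ring-closed silyloxy acid F6. HCl in MeOH/THF would then remove the silyl ether and relactonise through 16 to 17.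

Further compounds
F1 | step 6 | methyl (2E)-5-[(2R,3S)-3-(2-bromo-5-chloropentan-2-yl)-5-oxooxolan-2-yl]-2-methylpent-2-enoate (both epimers at the bromide carbon) | CC(Br)(CCCCl)[C@H]1CC(=O)O[C@@H]1CC/C=C(\C)C(=O)OC
F2 | step 9 | methyl 2-oxo-13,14,15,16,17-pentanor-8α,12-labdanolid-18-oate | O=C1O[C@@H]2CC[C@H]3[C@](C)(C(=O)OC)CC(=O)C[C@]3(C)[C@H]2C1
F3 | step 9 | methyl 2β-hydroxy-13,14,15,16,17-pentanor-8α,12-labdanolid-18-oate | O=C1O[C@@H]2CC[C@H]3[C@](C)(C(=O)OC)C[C@@H](O)C[C@]3(C)[C@H]2C1
F4 | step 8 | tert-butyldimethylsilyl ester of the 8-O-tert-butyldimethylsilyl ring-opened acid of 14 | ICCC[C@@]1(C)[C@H](C(C)C(=O)OC)CC[C@@H](O[Si](C)(C)C(C)(C)C)[C@@H]1CC(=O)O[Si](C)(C)C(C)(C)C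
F5 | step 8 | 8-O-tert-butyldimethylsilyl ring-opened acid of 14 | ICCC[C@@]1(C)[C@H](C(C)C(=O)OC)CC[C@@H](O[Si](C)(C)C(C)(C)C)[C@@H]1CC(=O)O
F6 | step 8 | 8α-(tert-butyldimethylsilyloxy)-18-methoxy-18-oxo-13,14,15,16,17-pentanorlabdan-12-oic acid | OC(=O)C[C@H]1[C@H](O[Si](C)(C)C(C)(C)C)CC[C@H]2[C@](C)(C(=O)OC)CCC[C@]12C
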